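The earlier runs and the new flask come from a simulation for an exercise.

If I want the target in the west flask at its asked time, I can solve the flask at both ends and join them: the early readings give the ladder of rates, and the late ones give the share of consumed substrate that ends as target.

| setting | west | south | flask |
|---|---|---|---|
| substrate | 0.13 M | 0.13 M | 0.13 M |
| reagent | 0.169 M | 0.169 M | 0.169 M |
| capture agent | 0.13 M | 0.26 M | 0.130 M |
| temperature | 35 °C | 41 °C | 35 °C |
| remark | the very flask that is asked about, followed so far | run made earlier |  |
| time |  |  | 5.0 d |

west run (percent of the substrate charged)

| time / d | target / % | substrate / % |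
|---|---|---|
| 0.333 | 16.2 | 37.6 |
| 0.500 | 26.4 | 29.7 |
| 0.833 | 42.6 | 22.2 |
| 1.67 | 64.3 | 17.5 |
| 2.50 | 70.6 | 15.2 |
| 4.00 | 77.8 | 14.7 |

south run (percent of the substrate charged)

| time / h | target / % | substrate / % |
|---|---|---|
| 3.00 | 10.7 | 40.9 |
| 8.00 | 34.2 | 23.7 |
| 15.0 | 55.0 | 17.9 |
| 25.0 | 69.8 | 16.3 |
| 30.0 | 68.3 | 14.2 |
| 40.0 | 75.3 | 13.3 |

(each reading ± 1 percentage point)

- what is taken out of target is counted as made
- the analysis behind the earlier runs scatters by 1 percentage point, standard deviation
- steps that have been proposed: 2 reagent -> self-condensation product; open intermediate -> target; open intermediate + capture agent -> trapped intermediate; substrate + reagent -> open intermediate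
- additions bring no volume worth counting

- Saturday's: at 5.0 d take out 90% of the target then present, then wait 2.5 d
- Monday's: change nothing and wait 2.5 d more
- Wednesday's: at 5.0 d raise the temperature by 15 K, then wait 2.5 d
- Tuesday's: at 5.0 d add reagent, 100% of the amount charged, then wait 2.5 d

1. target, in percent of the substrate first charged, at 5.0 d
2. which option adds most target ("none" when 2 percentage points or less is all one gets) (Saturday's / Monday's / Wednesday's / Tuesday's / none)
3. target present, with what was taken out counted in, in percent of the substrate first charged, after Saturday's
4. target present, with what was taken out counted in, in percent of the substrate first charged, after Tuesday's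

The proposed steps are these: substrate and reagent give open intermediate, which closes to target or meets capture agent to become trapped intermediate, while two reagent also condense with each other. On the top rung of the west run, substrate falls to 37.6% by 0.333 d, an average rate of 2.94 /d, while target reads 16.2%, so the flask then holds a gap of 46.2% that I read as mostly open intermediate. On the next rung that gap drains towards its last reading of 7.50%, and between 0.833 d and 1.67 d it does so at 1.14 /d, slower than the first rung. On the last rung, substrate moves by 0.5 percentage points between 2.50 d and 4.00 d, less than the scatter. Substrate has by then taken 0.111 M of the 0.169 M of reagent charged, so I read the stall as reagent lost to self-condensation, which makes reagent the limiting reagent here despite its 1.30 equivalents.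

Joining the ends, the last west reading gives 91.2% for what I call the keep, the share of consumed substrate that ends as target. The last south reading gives 86.9% with twice the capture agent and a warmer bath, and since two settings differ there, I hold the keep to the west settings. If substrate stays at its last reading, my reckoning for the west flask is 77.8% at 5.0 d, which simply repeats the last target reading, and if Tuesday's reagent consumes the remaining substrate, 91.2% after it, a gain of 13 points; the other options add no reagent, so I expect each to stay within 2 points.

The forecast, a little above me on the first figure, says 79% (range 77.5% to 81.5%), 79.2% after Saturday's (77.5% to 83%) and 91% after Tuesday's (87.5% to 94%), and it chooses Tuesday's, holding that “Removing target, waiting or heating gives essentially nothing, unless the trap is slightly reversible.”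

The simulation gives 77.2% at 5.0 d, 77.6% after Saturday's and 89.7% after Tuesday's, and its choice is Tuesday's, which gains 12 points against 0.46 points for Wednesday's.

    2 reagent → self-condensation product (k = 0.501 /M/h, Ea = 68.0 kJ/mol)
    open intermediate → target (k = 0.0537 /h, Ea = 114 kJ/mol)
    open intermediate + capture agent → trapped intermediate (k = 0.0451 /M/h, Ea = 85.0 kJ/mol)
    substrate + reagent → open intermediate (k = 1.82 /M/h, Ea = 79.0 kJ/mol)
    (constants at 35 °C)

At 5.00 d the west flask holds 0.13% of its reagent charge and 0.318% of open intermediate beside 14.4% of substrate, and waiting gains 0.39 points. The keep of this flask then comes to 90.2%. The neighbour charged with 0.42 M of reagent, 3.23 equiv, ends with 0.35% of its substrate unconsumed, so the keep read from the west run reckons 90.9% of target for it, and that neighbour gives 90.1%.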